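**Plan**

- Numbering: ring A is C1 (C=O), C2=C3, C4 (OMe), C5, C6 (quaternary); the side chain is C7 (CHMe) and C8 (CHOH–aryl); the allyl group is C9–C11.
- Enabling feature: the C1 and C4 oxygens lie para across the C2=C3 alkene of ring A, so ring A is a ring-opened 7-oxanorbornene (a furan plus an alkene). The C8 oxygen can be the alkoxy group of a 2-alkoxyfuran whose oxygen-bearing carbon is C1.
- Retrosynthesis: the C1 ketone, C8–OH and C4–OMe go back to a bridged ketal; then C1–C6 and C4–C5 are cut (tethered furan [4+2]); then the furan–O(C8) bond; then C6=CH2, C6–C9 and C7–C8 (aldol).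
- Forward: the chain C8–C7–C6 is built first, the furan is hung on O–C8, and one cycloaddition closes the tetrahydrofuran, the oxygen bridge and carbocycle A together. The bridge and then the tether are opened.
- Stereochemistry: C7 and C8 come from an auxiliary-controlled syn aldol. C6 and C4 come from the exo geometry of the tethered cycloaddition, relayed from C7/C8. C4 keeps the bridge oxygen.

Key step: step 8

Assumption: the ketal carbon C1 of the three bicyclic ketals that follow the cycloadduct is drawn as the cis-fused epimer; this centre is erased when C1 becomes the ketone.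

Assumption: the target is taken to exist as the open γ-hydroxy ketone, as drawn, and not as its cyclic hemiketal.

**Step 1**
Reactants: 1 3,4-dimethoxybenzaldehyde; 2 (4S)-4-benzyl-3-propanoyl-1,3-oxazolidin-2-one
Product: 5 (4S)-4-benzyl-3-[(2S,3S)-3-(3,4-dimethoxyphenyl)-3-hydroxy-2-methylpropanoyl]-1,3-oxazolidin-2-one, via Z-dibutylboron enolate 3 (not isolated), via dibutylboron aldolate 4 (not isolated)
Conditions: 2, Bu2BOTf, i-Pr2NEt, CH2Cl2, 0 °C; 1, −78 to 0 °C; then H2O2, MeOH, pH 7 buffer, 0 °C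
Reagents that add atoms: none
Why: Evans syn aldol, in which the Z boron enolate should react through a chair Zimmerman–Traxler transition state on the face away from the benzyl group, setting C7 and C8 as the 2S,3S syn pair.

**Step 2**
Reactants: 5
Product: 6 (2S,3S)-3-(3,4-dimethoxyphenyl)-3-hydroxy-N-methoxy-N,2-dimethylpropanamide
Conditions: MeNH(OMe)·HCl, AlMe3, CH2Cl2, −10 to 0 °C; aq. potassium sodium tartrate
Reagents that add atoms: N,O-dimethylhydroxylamine hydrochloride, CNOC.Cl
Why: Aluminium amide transamination to the Weinreb amide is assisted by the free β-hydroxyl and should release the auxiliary without touching C7 or C8.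

**Step 3**
Reactants: 6
Product: 7 (2S,3S)-3-[(tert-butyldimethylsilyl)oxy]-3-(3,4-dimethoxyphenyl)-N-methoxy-N,2-dimethylpropanamide
Conditions: TBSOTf, 2,6-lutidine, CH2Cl2, 0 °C
Reagents that add atoms: tert-butyldimethylsilyl trifluoromethanesulfonate, CC(C)(C)[Si](C)(C)OS(=O)(=O)C(F)(F)F
Why: Silylation of a secondary alcohol with a silyl triflate and a hindered base blocks retro-aldol cleavage and alkoxide chemistry in the next two steps.

**Step 4**
Reactants: 7; 8 allylmagnesium bromide
Product: 10 (1S,2S)-1-[(tert-butyldimethylsilyl)oxy]-1-(3,4-dimethoxyphenyl)-2-methylhex-5-en-3-one, via bromomagnesium hemiaminal alkoxide 9 (not isolated)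
Conditions: THF, −78 to −20 °C; cold aq. NH4Cl quench at −78 °C
Reagents that add atoms: none
Why: Weinreb ketone synthesis, in which chelate 9 should persist until the cold quench, so that one allyl group is transferred and the β,γ-unsaturated ketone appears only at work-up.

**Step 5**
Reactants: 10
Product: 11 tert-butyl{[(1S,2R)-1-(3,4-dimethoxyphenyl)-2-methyl-3-methylidenehex-5-en-1-yl]oxy}dimethylsilane
Conditions: Cp2TiMe2, toluene–THF, 65 °C, dark
Reagents that add atoms: dimethyltitanocene (Cp2TiMe2), C[Ti+2]C.c1cc[cH-]c1.c1cc[cH-]c1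
Why: Petasis methylenation with the non-basic titanium methylidene should convert the enolisable ketone into the 1,1-disubstituted alkene without epimerising C7 or moving the allyl double bond.

**Step 6**
Reactants: 11
Product: 12 (1S,2R)-1-(3,4-dimethoxyphenyl)-2-methyl-3-methylidenehex-5-en-1-ol
Conditions: Bu4NF, THF, 0 °C to rt
Reagents that add atoms: none
Why: Fluoride-induced desilylation cleaves only the Si–O bond, since nothing else in the skipped diene is fluoride-labile.

**Step 7**
Reactants: 12; 13 2-bromofuran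
Product: 14 2-{[(1S,2R)-1-(3,4-dimethoxyphenyl)-2-methyl-3-methylidenehex-5-en-1-yl]oxy}furan
Conditions: 13 (3 equiv), CuI (10 mol %), 3,4,7,8-tetramethyl-1,10-phenanthroline (20 mol %), Cs2CO3, toluene, 100 °C
Reagents that add atoms: none
Why: Ullmann-type copper-catalysed C–O coupling of a secondary alcohol with a heteroaryl bromide runs under weakly basic conditions, which the acid-sensitive furyl ether, the diene and both stereocentres should tolerate.

**Step 8**
Reactants: 14
Product: 15 (1R,3S,4R,5S,7S)-3-(3,4-dimethoxyphenyl)-4-methyl-5-(prop-2-en-1-yl)-2,10-dioxatricyclo[5.2.1.0(1,5)]dec-8-ene (exo 7-oxanorbornene cycloadduct with the bridgehead ketal at C1)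
Conditions: toluene (0.01 M), BHT (cat.), solid K2CO3, sealed tube, 130 °C
Reagents that add atoms: none
Why: Proposed new method: on heating, the electron-rich 2-alkoxyfuran should add as the diene across the tethered 1,1-disubstituted alkene in a concerted, asynchronous thermal [4+2] cycloaddition that forms C1–C6 and C4–C5; the nearest known reaction type is the intramolecular furan Diels–Alder of 2-amido- and 2-alkylthiofurans, and of furfuryl 2-substituted-allyl amines, with unactivated alkenes. The tetrahydrofuran (C1–O–C8–C7–C6) closes in the exo mode because the three-atom tether cannot reach the endo position, and the same event closes carbocycle A as the boat of a 7-oxanorbornene bridged by the former furan oxygen. The exo tether fixes C1, C4 and C6 relative to one another (C7 exo and syn to the oxygen bridge, allyl endo), which is the relation that later places the C4 oxygen cis to the C7 branch and trans to allyl. The alkene face used relative to C7 and C8 is decided in the forming tetrahydrofuran, where the wanted adduct keeps the C7 methyl and C8 aryl on the face of the bridge oxygen and C5, away from the endo allyl and the etheno bridge; this preference is expected but not assured, and since furan cycloadditions are reversible at this temperature the mixture should drift toward the less crowded adduct. Site selectivity rests on ring size, because the allyl alkene could react only through a seven-membered tether ring, and the adduct cannot decay by the usual ring opening and aromatisation because C6 is quaternary.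

**Step 9**
Reactants: 15
Product: 16 (2S,3R,3aS,5S,7aS)-2-(3,4-dimethoxyphenyl)-7a-methoxy-3-methyl-3a-(prop-2-en-1-yl)-2,3,3a,4,5,7a-hexahydro-1-benzofuran-5-ol
Conditions: PPTS (cat.), MeOH, 0 °C to rt; Et3N quench
Reagents that add atoms: methanol, CO
Why: Acid-catalysed transketalisation, in which the strained C1–O bridge bond should ionise to an oxocarbenium ion stabilised by the tetrahydrofuran oxygen (the alternative cation would sit at a bridgehead); methanol adds at C1 and the bridge oxygen remains as the C4 hydroxyl with its configuration untouched.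

**Step 10**
Reactants: 16
Product: 18 (2S,3R,3aS,5S,7aS)-2-(3,4-dimethoxyphenyl)-5,7a-dimethoxy-3-methyl-3a-(prop-2-en-1-yl)-2,3,3a,4,5,7a-hexahydro-1-benzofuran, via sodium alkoxide 17 (not isolated)
Conditions: NaH, THF, 0 °C; MeI, 0 °C to rt
Reagents that add atoms: iodomethane, CI
Why: Williamson ether synthesis on the only free hydroxyl, the C8 oxygen being held in the ketal, and the ketal and alkenes being inert to NaH and MeI.

**Step 11**
Reactants: 18
Product: 20 (4S,6S)-6-[(1S,2R)-1-(3,4-dimethoxyphenyl)-1-hydroxypropan-2-yl]-4-methoxy-6-(prop-2-en-1-yl)cyclohex-2-en-1-one, via cyclic hemiketal 19 (not isolated)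
Conditions: PPTS (cat.), acetone–H2O (4:1), rt
Reagents that add atoms: water, O
Why: Mild acid hydrolysis of the mixed ketal should pass through hemiketal 19, which opens to the C1 ketone and the C8 hydroxyl; the quaternary C6 blocks enolisation on that side and the allylic C4 methyl ether should survive this acidity.

**Compound list**

1 | 3,4-dimethoxybenzaldehyde | COc1ccc(C=O)cc1OC | starting material
2 | (4S)-4-benzyl-3-propanoyl-1,3-oxazolidin-2-one | CCC(=O)N1[C@@H](Cc2ccccc2)COC1=O | starting material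
3 | Z-dibutylboron enolate of 2 (formed in the flask) | C/C=C(\OB(CCCC)CCCC)N1[C@@H](Cc2ccccc2)COC1=O | intermediate
4 | dibutylboron aldolate of 5 (formed in the flask) | O=C([C@@H](C)[C@H](OB(CCCC)CCCC)c1ccc(OC)c(OC)c1)N1[C@@H](Cc2ccccc2)COC1=O | intermediate
5 | (4S)-4-benzyl-3-[(2S,3S)-3-(3,4-dimethoxyphenyl)-3-hydroxy-2-methylpropanoyl]-1,3-oxazolidin-2-one | O=C([C@@H](C)[C@H](O)c1ccc(OC)c(OC)c1)N1[C@@H](Cc2ccccc2)COC1=O | intermediate
6 | (2S,3S)-3-(3,4-dimethoxyphenyl)-3-hydroxy-N-methoxy-N,2-dimethylpropanamide | CON(C)C(=O)[C@@H](C)[C@H](O)c1ccc(OC)c(OC)c1 | intermediate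
7 | (2S,3S)-3-[(tert-butyldimethylsilyl)oxy]-3-(3,4-dimethoxyphenyl)-N-methoxy-N,2-dimethylpropanamide | CON(C)C(=O)[C@@H](C)[C@H](O[Si](C)(C)C(C)(C)C)c1ccc(OC)c(OC)c1 | intermediate
8 | allylmagnesium bromide | C=CC[Mg]Br | starting material
9 | bromomagnesium hemiaminal alkoxide from 7 and 8 (formed in the flask) | C=CCC(O[Mg]Br)(N(C)OC)[C@@H](C)[C@H](O[Si](C)(C)C(C)(C)C)c1ccc(OC)c(OC)c1 | intermediate
10 | (1S,2S)-1-[(tert-butyldimethylsilyl)oxy]-1-(3,4-dimethoxyphenyl)-2-methylhex-5-en-3-one | C=CCC(=O)[C@@H](C)[C@H](O[Si](C)(C)C(C)(C)C)c1ccc(OC)c(OC)c1 | intermediate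
11 | tert-butyl{[(1S,2R)-1-(3,4-dimethoxyphenyl)-2-methyl-3-methylidenehex-5-en-1-yl]oxy}dimethylsilane | C=CCC(=C)[C@@H](C)[C@H](O[Si](C)(C)C(C)(C)C)c1ccc(OC)c(OC)c1 | intermediate
12 | (1S,2R)-1-(3,4-dimethoxyphenyl)-2-methyl-3-methylidenehex-5-en-1-ol | C=CCC(=C)[C@@H](C)[C@H](O)c1ccc(OC)c(OC)c1 | intermediate
13 | 2-bromofuran | Brc1ccco1 | starting material
14 | 2-{[(1S,2R)-1-(3,4-dimethoxyphenyl)-2-methyl-3-methylidenehex-5-en-1-yl]oxy}furan | C=CCC(=C)[C@@H](C)[C@H](Oc1ccco1)c1ccc(OC)c(OC)c1 | intermediate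
15 | (1R,3S,4R,5S,7S)-3-(3,4-dimethoxyphenyl)-4-methyl-5-(prop-2-en-1-yl)-2,10-dioxatricyclo[5.2.1.0(1,5)]dec-8-ene | C=CC[C@@]12C[C@H]3C=C[C@@]1(O3)O[C@H](c1ccc(OC)c(OC)c1)[C@@H]2C | intermediate
16 | (2S,3R,3aS,5S,7aS)-2-(3,4-dimethoxyphenyl)-7a-methoxy-3-methyl-3a-(prop-2-en-1-yl)-2,3,3a,4,5,7a-hexahydro-1-benzofuran-5-ol | C=CC[C@@]12C[C@H](O)C=C[C@]1(OC)O[C@H](c1ccc(OC)c(OC)c1)[C@@H]2C | intermediate
17 | sodium alkoxide of 16 (formed in the flask) | C=CC[C@@]12C[C@H]([O-])C=C[C@]1(OC)O[C@H](c1ccc(OC)c(OC)c1)[C@@H]2C.[Na+] | intermediate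
18 | (2S,3R,3aS,5S,7aS)-2-(3,4-dimethoxyphenyl)-5,7a-dimethoxy-3-methyl-3a-(prop-2-en-1-yl)-2,3,3a,4,5,7a-hexahydro-1-benzofuran | C=CC[C@@]12C[C@H](OC)C=C[C@]1(OC)O[C@H](c1ccc(OC)c(OC)c1)[C@@H]2C | intermediate
19 | (2S,3R,3aS,5S,7aS)-2-(3,4-dimethoxyphenyl)-5-methoxy-3-methyl-3a-(prop-2-en-1-yl)-2,3,3a,4,5,7a-hexahydro-1-benzofuran-7a-ol (formed in the flask) | C=CC[C@@]12C[C@H](OC)C=C[C@]1(O)O[C@H](c1ccc(OC)c(OC)c1)[C@@H]2C | intermediate
20 | (4S,6S)-6-[(1S,2R)-1-(3,4-dimethoxyphenyl)-1-hydroxypropan-2-yl]-4-methoxy-6-(prop-2-en-1-yl)cyclohex-2-en-1-one | C=CC[C@@]1([C@@H](C)[C@H](O)c2ccc(OC)c(OC)c2)C[C@H](OC)C=CC1=O | target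

**Step count**

Total: 11 steps. Longest linear sequence: 11 steps (1 and 2 to 20).

**Steps most likely to fail**

1. Step 8. The cycloaddition may stall at an unfavourable equilibrium, may use the wrong alkene face relative to C7/C8, or the furyl ether may be lost first by ionisation of the benzylic C8–O bond with oxygen-to-carbon migration. The fallback gives up the cycloaddition and builds ring A on a lactone template by known reactions; it sets out from 1 and rejoins the route at 20.
   - Lactone: Brown syn-crotylation of 1 with (−)-Ipc2B[(Z)-crotyl] (from (+)-α-pinene; Si-face attack) should give (1S,2R)-1-(3,4-dimethoxyphenyl)-2-methylbut-3-en-1-ol F1. Hydroboration–oxidation (9-BBN; NaOH, H2O2) gives (1S,2R)-1-(3,4-dimethoxyphenyl)-2-methylbutane-1,4-diol F2. Oxidative lactonisation (TEMPO, PhI(OAc)2) gives the cis lactone (4R,5S)-5-(3,4-dimethoxyphenyl)-4-methyloxolan-2-one F3, whose carbonyl is C1.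
   - C5–C2 unit: Stork–Zhao olefination of (S)-2,2-dimethyl-1,3-dioxolane-4-carbaldehyde (Ph3PCH2I iodide, NaN(SiMe3)2) gives (4R)-4-[(Z)-2-iodoethenyl]-2,2-dimethyl-1,3-dioxolane F4. Aqueous AcOH gives (2R,3Z)-4-iodobut-3-ene-1,2-diol F5. I2, PPh3 and imidazole give the primary iodide (2R,3Z)-1,4-diiodobut-3-en-2-ol F6. MeOTf with 2,6-di-tert-butyl-4-methylpyridine gives (1Z,3R)-1,4-diiodo-3-methoxybut-1-ene F7.
   - Assembly: alkylation of the lithium enolate of F3 (LiN(i-Pr)2, THF–DMPU) with F7 gives (4R,5S)-5-(3,4-dimethoxyphenyl)-3-[(2S,3Z)-4-iodo-2-methoxybut-3-en-1-yl]-4-methyloxolan-2-one F8. A second enolate alkylation with allyl bromide, anti to the cis methyl and aryl groups, gives (3S,4R,5S)-5-(3,4-dimethoxyphenyl)-3-[(2S,3Z)-4-iodo-2-methoxybut-3-en-1-yl]-4-methyl-3-(prop-2-en-1-yl)oxolan-2-one F9, with allyl trans to the C7 methyl.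
   - Ring closure: iodine–lithium exchange (t-BuLi, −78 °C) lets the Z-vinyllithium add to the lactone carbonyl; this closes ring A and frees the C8 alkoxide, so work-up should give 20.

2. Step 7. The copper alkoxide may fail to engage the electron-rich bromofuran, or the furyl ether may be lost to acid traces or to premature cycloaddition at the coupling temperature. The fallback sets out from 12 and returns at 14. The sodium alkoxide of 12 (NaH, DMF, 0 °C) displaces bromide from 5-bromofuran-2-carbaldehyde by addition–elimination, activated by the formyl group, to give 5-{[(1S,2R)-1-(3,4-dimethoxyphenyl)-2-methyl-3-methylidenehex-5-en-1-yl]oxy}furan-2-carbaldehyde F10. Decarbonylation with RhCl(PPh3)3 (1 equiv, toluene, 110 °C) then removes the formyl group and gives 14; if the cycloaddition follows in the same pot, the material arrives as 15.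

3. Step 4. The β,γ-unsaturated ketone may slide into conjugation, with loss of configuration at C7 through the dienol, during quench, chromatography or the methylenation that follows; over-addition of the allyl reagent is the lesser danger. The fallback avoids any allyl ketone; it sets out from 7 and returns at 11. MeMgBr converts 7 into the methyl ketone (3S,4S)-4-[(tert-butyldimethylsilyl)oxy]-4-(3,4-dimethoxyphenyl)-3-methylbutan-2-one F11. Kinetic deprotonation at the methyl group (KN(SiMe3)2, −78 °C) and PhNTf2 give (3S,4S)-4-[(tert-butyldimethylsilyl)oxy]-4-(3,4-dimethoxyphenyl)-3-methylbut-1-en-2-yl trifluoromethanesulfonate F12. Stille coupling with allyltributylstannane (Pd(PPh3)4, LiCl, THF, 60 °C) gives 11.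

**Further compounds**

F1 | step 8 | (1S,2R)-1-(3,4-dimethoxyphenyl)-2-methylbut-3-en-1-ol | C=C[C@@H](C)[C@H](O)c1ccc(OC)c(OC)c1
F2 | step 8 | (1S,2R)-1-(3,4-dimethoxyphenyl)-2-methylbutane-1,4-diol | OCC[C@@H](C)[C@H](O)c1ccc(OC)c(OC)c1
F3 | step 8 | (4R,5S)-5-(3,4-dimethoxyphenyl)-4-methyloxolan-2-one | O=C1C[C@@H](C)[C@@H](c2ccc(OC)c(OC)c2)O1
F4 | step 8 | (4R)-4-[(Z)-2-iodoethenyl]-2,2-dimethyl-1,3-dioxolane | CC1(C)OC[C@@H](/C=C\I)O1
F5 | step 8 | (2R,3Z)-4-iodobut-3-ene-1,2-diol | OC[C@H](O)/C=C\I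
F6 | step 8 | (2R,3Z)-1,4-diiodobut-3-en-2-ol | IC[C@H](O)/C=C\I
F7 | step 8 | (1Z,3R)-1,4-diiodo-3-methoxybut-1-ene | IC[C@H](OC)/C=C\I
F8 | step 8 | (4R,5S)-5-(3,4-dimethoxyphenyl)-3-[(2S,3Z)-4-iodo-2-methoxybut-3-en-1-yl]-4-methyloxolan-2-one (C3 epimers) | O=C1C(C[C@H](OC)/C=C\I)[C@@H](C)[C@@H](c2ccc(OC)c(OC)c2)O1
F9 | step 8 | (3S,4R,5S)-5-(3,4-dimethoxyphenyl)-3-[(2S,3Z)-4-iodo-2-methoxybut-3-en-1-yl]-4-methyl-3-(prop-2-en-1-yl)oxolan-2-one | C=CC[C@]1(C[C@H](OC)/C=C\I)[C@@H](C)[C@@H](c2ccc(OC)c(OC)c2)OC1=O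
F10 | step 7 | 5-{[(1S,2R)-1-(3,4-dimethoxyphenyl)-2-methyl-3-methylidenehex-5-en-1-yl]oxy}furan-2-carbaldehyde | C=CCC(=C)[C@@H](C)[C@H](Oc1ccc(C=O)o1)c1ccc(OC)c(OC)c1
F11 | step 4 | (3S,4S)-4-[(tert-butyldimethylsilyl)oxy]-4-(3,4-dimethoxyphenyl)-3-methylbutan-2-one | CC(=O)[C@@H](C)[C@H](O[Si](C)(C)C(C)(C)C)c1ccc(OC)c(OC)c1
F12 | step 4 | (3S,4S)-4-[(tert-butyldimethylsilyl)oxy]-4-(3,4-dimethoxyphenyl)-3-methylbut-1-en-2-yl trifluoromethanesulfonate | C=C(OS(=O)(=O)C(F)(F)F)[C@@H](C)[C@H](O[Si](C)(C)C(C)(C)C)c1ccc(OC)c(OC)c1
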